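**Retrosynthetic overview**

1. Target 28 comes from bis-silyl ether 27 by desilylation. The oxepinone (ring numbering O1, C2(=O), C3, C4, C5, C6, C7; side-chain carbinol C1′) is the only ring and is cut at two bonds at once, O1–C7 and C2–C3.
2. Enabling feature: the O1–C2(=O) segment of the ring is a CO2 unit held between the sp2 carbon C3 and the quaternary carbon C7, and C7 carries on its exocyclic neighbour C1′ a free hydroxyl. This is the imprint of a (Z)-trisubstituted epoxide opened at its methyl-bearing carbon, so 27 comes from CO2 and the acyclic (Z)-iodoalkene epoxide 23 (lithiation, carboxylation and 7-exo lactonisation in one flask).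
3. 23 comes from epoxy aldehyde 13 and the iodo ylide made from phosphonium salt 19; the iodo-Wittig sets the (Z)-iodoalkene that becomes C3=C4.
4. 13 comes from nerol (1): silylation, cleavage of the remote alkene, Still–Gennari olefination, reduction, Sharpless epoxidation (source of both stereocentres), two-carbon extension. 19 comes from phosphonium salt 14 and silyloxyacetone 15.
5. Ring order: the temporary oxirane is made first (step 6); the oxepinone is closed in step 13.

Key step: step 13

Abbreviation: TBS = tert-butyldimethylsilyl; TBSO = its ether oxygen.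
Assumption (chemistry): L-(+)-diethyl tartrate is taken to epoxidise allylic alcohol 8 with the same facial sense with which it converts nerol into (2S,3R)-2,3-epoxynerol, which gives the (2S,3R)-oxirane needed here.

**Step 1**
Reactants: 1 nerol [(2Z)-3,7-dimethylocta-2,6-dien-1-ol]
Product: 2 nerol TBS ether tert-butyl{[(2Z)-3,7-dimethylocta-2,6-dien-1-yl]oxy}dimethylsilane
Conditions: TBSCl, imidazole, CH2Cl2, 0 °C to rt
Reagents that add atoms: tert-butyldimethylsilyl chloride CC(C)(C)[Si](C)(C)Cl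
Why: Imidazole-mediated silylation of the primary allylic alcohol (silyl ether formation) masks the hydroxyl for all later organometallic steps; no stereocentre is formed.

**Step 2**
Reactants: 2 nerol TBS ether
Product: 3 racemic epoxide tert-butyl{[(2Z)-5-(3,3-dimethyloxiran-2-yl)-3-methylpent-2-en-1-yl]oxy}dimethylsilane
Conditions: mCPBA, NaHCO3, CH2Cl2, −20 to 0 °C
Reagents that add atoms: 3-chloroperoxybenzoic acid O=C(OO)c1cccc(Cl)c1
Why: Prilezhaev epoxidation should select the electron-rich remote alkene over the alkene deactivated by the allylic silyloxy group; the new stereocentre is racemic and is destroyed in step 3.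

**Step 3**
Reactants: 3 racemic epoxide
Product: 4 aldehyde (4Z)-6-(TBSO)-4-methylhex-4-enal
Conditions: H5IO6, THF–Et2O, 0 °C
Reagents that add atoms: none
Why: Periodic acid should cleave the trisubstituted epoxide oxidatively to the aldehyde and acetone (Malaprade-type cleavage) without touching the (Z)-alkene.

**Step 4**
Reactants: 4 aldehyde; 5 ethyl 2-[bis(2,2,2-trifluoroethoxy)phosphoryl]propanoate
Product: 7 ethyl (2Z,6Z)-8-(TBSO)-2,6-dimethylocta-2,6-dienoate, via potassium phosphonate carbanion 6 (not isolated)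
Conditions: KN(SiMe3)2, 18-crown-6, THF, −78 °C; then 4
Reagents that add atoms: potassium bis(trimethylsilyl)amide C[Si](C)(C)[N-][Si](C)(C)C.[K+] (its potassium stays only in intermediate 6)
Why: Still–Gennari olefination with the electron-poor bis(trifluoroethyl) phosphonate is kinetically (Z)-selective and places the ester carbon cis to the chain, which fixes the cis relationship needed in the later epoxide.

**Step 5**
Reactants: 7 (Z,Z)-dienoate
Product: 8 allylic alcohol (2Z,6Z)-8-(TBSO)-2,6-dimethylocta-2,6-dien-1-ol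
Conditions: i-Bu2AlH, CH2Cl2, −78 °C; aq. potassium sodium tartrate
Reagents that add atoms: none
Why: 1,2-Reduction of the unsaturated ester by the aluminium hydride gives the allylic alcohol with the alkene geometry unchanged.

**Step 6**
Reactants: 8 allylic alcohol
Product: 9 epoxy alcohol [(2S,3R)-3-[(3Z)-5-(TBSO)-3-methylpent-3-en-1-yl]-2-methyloxiran-2-yl]methanol
Conditions: Ti(OiPr)4 (10 mol %), L-(+)-diethyl tartrate (12 mol %), t-BuOOH, 4 Å molecular sieves, CH2Cl2, −20 °C
Reagents that add atoms: tert-butyl hydroperoxide CC(C)(C)OO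
Why: Sharpless asymmetric epoxidation delivers oxygen only to the alkene bearing the free allylic hydroxyl and sets both oxirane stereocentres (2S,3R) by reagent control of the titanium tartrate catalyst, the cis-epoxide following from the (Z)-alkene.

**Step 7**
Reactants: 9 epoxy alcohol
Product: 11 epoxy nitrile 3-[(2S,3R)-3-[(3Z)-5-(TBSO)-3-methylpent-3-en-1-yl]-2-methyloxiran-2-yl]propanenitrile, via epoxy triflate 10 (not isolated)
Conditions: Tf2O, 2,6-lutidine, CH2Cl2, −78 °C; then LiCH2CN (from MeCN, n-BuLi), THF, −78 °C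
Reagents that add atoms: acetonitrile CC#N; triflic anhydride O=S(=O)(OS(=O)(=O)C(F)(F)F)C(F)(F)F (its CF3SO2 group stays only in intermediate 10)
Why: SN2 alkylation of the nitrile-stabilised carbanion by the primary triflate should outrun attack on the unactivated epoxide at −78 °C, adding the two carbons that become C5 and C4 of the ring without touching the stereocentres.

**Step 8**
Reactants: 11 epoxy nitrile
Product: 13 epoxy aldehyde 3-[(2S,3R)-3-[(3Z)-5-(TBSO)-3-methylpent-3-en-1-yl]-2-methyloxiran-2-yl]propanal, via N-aluminio imine 12 (not isolated)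
Conditions: i-Bu2AlH, toluene, −78 °C; then pH 7 aq. potassium sodium tartrate, silica gel
Reagents that add atoms: water O (aldehyde oxygen); diisobutylaluminium hydride CC(C)C[AlH]CC(C)C (its aluminium and isobutyl groups stay only in intermediate 12)
Why: Single hydride addition to the nitrile and hydrolysis of the metallo-imine (nitrile-to-aldehyde reduction) should give the aldehyde while the epoxide survives at −78 °C.

**Step 9**
Reactants: 14 (4-hydroxybutyl)triphenylphosphonium bromide; 15 1-(TBSO)propan-2-one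
Product: 17 alcohol (4Z)-6-(TBSO)-5-methylhex-4-en-1-ol, via alkoxide ylide 16 (not isolated)
Conditions: KN(SiMe3)2 (2 equiv), THF, 0 °C; then 15, −78 °C to rt
Reagents that add atoms: potassium bis(trimethylsilyl)amide C[Si](C)(C)[N-][Si](C)(C)C.[K+] (its potassium stays only in intermediate 16)
Why: Wittig olefination of an α-silyloxy ketone with a non-stabilised ylide under salt-free conditions, a substrate class that gives the (Z)-trisubstituted allylic ether with the oxygenated carbon cis to the ylide-derived chain.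

**Step 10**
Reactants: 17 alcohol
Product: 18 iodide tert-butyl{[(2Z)-6-iodo-2-methylhex-2-en-1-yl]oxy}dimethylsilane
Conditions: I2, PPh3, imidazole, CH2Cl2, 0 °C
Reagents that add atoms: iodine II
Why: Appel-type iodination converts the primary alcohol to the iodide by SN2 displacement of the oxyphosphonium group.

**Step 11**
Reactants: 18 iodide
Product: 19 phosphonium salt [(4Z)-6-(TBSO)-5-methylhex-4-en-1-yl]triphenylphosphonium iodide
Conditions: PPh3, MeCN, 80 °C
Reagents that add atoms: triphenylphosphine c1ccc(cc1)P(c1ccccc1)c1ccccc1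
Why: SN2 quaternisation of triphenylphosphine by the primary iodide gives the salt needed for the iodo ylide.

**Step 12**
Reactants: 13 epoxy aldehyde; 19 phosphonium salt
Product: 23 (Z)-iodoalkene epoxide (2S,3R)-2-[(3Z,7Z)-9-(TBSO)-4-iodo-8-methylnona-3,7-dien-1-yl]-3-[(3Z)-5-(TBSO)-3-methylpent-3-en-1-yl]-2-methyloxirane, via phosphonium ylide 20 (not isolated), via iodophosphonium iodide 21 (not isolated), via iodo ylide 22 (not isolated)
Conditions: n-BuLi, THF, 0 °C; I2, −78 °C; NaN(SiMe3)2, −78 to −20 °C; then 13, −78 °C to rt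
Reagents that add atoms: iodine II
Why: Stork–Zhao-type iodo-olefination: kinetic oxaphosphetane formation from the α-iodo ylide should place iodine cis to the aldehyde-derived chain, giving the (Z)-iodoalkene, while the epoxide is inert to the ylide.

**Step 13**
Reactants: 23 (Z)-iodoalkene epoxide
Product: 27 bis-TBS lactone (7R)-3-[(3Z)-5-(TBSO)-4-methylpent-3-en-1-yl]-7-[(1R,4Z)-6-(TBSO)-1-hydroxy-4-methylhex-4-en-1-yl]-7-methyl-6,7-dihydrooxepin-2(5H)-one, via alkenyllithium 24 (not isolated), via lithium carboxylate 25 (not isolated), via epoxy acid 26 (not isolated)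
Conditions: n-BuLi (1.05 equiv), Et2O, −78 °C; CO2 (gas), −78 to −20 °C; then camphorsulfonic acid (1.2 equiv), CH2Cl2, high dilution, −20 °C to rt
Reagents that add atoms: carbon dioxide O=C=O; n-butyllithium [Li]CCCC (its lithium stays only in intermediates 24 and 25)
Why: Iodine–lithium exchange gives alkenyllithium 24 with retention of the (Z)-geometry, CO2 is captured at the lithiated carbon to forge C2–C3 (carboxylate 25), and after protonation the carboxyl group of 26, held cis to the C4–C5–C6 tether, opens the acid-activated epoxide at its methyl-bearing carbon to forge O1–C7. The closest known reaction types are the carboxylation of alkenyllithiums with CO2 and the acid-catalysed hydroxy-lactonisation of epoxy carboxylic acids. The oxepinone closes in a 7-exo-tet mode, the breaking epoxide C–O bond lying outside the new ring. C7 is set by inversion at the quaternary epoxide carbon and C1′ is the untouched second epoxide carbon, so both stereocentres are relayed from the Sharpless step and the O1/OH relationship follows from the cis-epoxide. The step needs attack at the tertiary rather than the secondary epoxide carbon, and lactonisation rather than cationic rearrangement or participation of the remote alkenes: the tertiary site is favoured both electronically and by ring size (7-exo against 8-endo), the (Z)-alkene pre-organises the acid, and the allylic silyloxy groups deactivate the two trisubstituted alkenes. Because the exchange is run with n-BuLi, no iodide salt is present when the acid is added, so no halide competes for the epoxide.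

**Step 14**
Reactants: 27 bis-TBS lactone
Product: 28 target (7R)-7-[(1R,4Z)-1,6-dihydroxy-4-methylhex-4-en-1-yl]-3-[(3Z)-5-hydroxy-4-methylpent-3-en-1-yl]-7-methyl-6,7-dihydrooxepin-2(5H)-one
Conditions: HF·pyridine, pyridine, THF, 0 °C to rt
Reagents that add atoms: none
Why: Fluoride-driven cleavage of both primary silyl ethers (Si–F bond formation) under buffered conditions should leave the unsaturated lactone, the alkenes and both stereocentres untouched.

**Compound list**

1 | nerol, (2Z)-3,7-dimethylocta-2,6-dien-1-ol | CC(C)=CCC/C(C)=C\CO | starting material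
2 | tert-butyl{[(2Z)-3,7-dimethylocta-2,6-dien-1-yl]oxy}dimethylsilane | CC(C)=CCC/C(C)=C\CO[Si](C)(C)C(C)(C)C | intermediate
3 | tert-butyl{[(2Z)-5-(3,3-dimethyloxiran-2-yl)-3-methylpent-2-en-1-yl]oxy}dimethylsilane (racemic) | CC1(C)OC1CC/C(C)=C\CO[Si](C)(C)C(C)(C)C | intermediate
4 | (4Z)-6-(TBSO)-4-methylhex-4-enal | O=CCC/C(C)=C\CO[Si](C)(C)C(C)(C)C | intermediate
5 | ethyl 2-[bis(2,2,2-trifluoroethoxy)phosphoryl]propanoate | CCOC(=O)C(C)P(=O)(OCC(F)(F)F)OCC(F)(F)F | starting material
6 | potassium carbanion of 5 | CCOC(=O)[C-](C)P(=O)(OCC(F)(F)F)OCC(F)(F)F.[K+] | intermediate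
7 | ethyl (2Z,6Z)-8-(TBSO)-2,6-dimethylocta-2,6-dienoate | CCOC(=O)/C(C)=C\CC/C(C)=C\CO[Si](C)(C)C(C)(C)C | intermediate
8 | (2Z,6Z)-8-(TBSO)-2,6-dimethylocta-2,6-dien-1-ol | OC/C(C)=C\CC/C(C)=C\CO[Si](C)(C)C(C)(C)C | intermediate
9 | [(2S,3R)-3-[(3Z)-5-(TBSO)-3-methylpent-3-en-1-yl]-2-methyloxiran-2-yl]methanol | OC[C@]1(C)O[C@@H]1CC/C(C)=C\CO[Si](C)(C)C(C)(C)C | intermediate
10 | triflate of 9, [(2S,3R)-3-[(3Z)-5-(TBSO)-3-methylpent-3-en-1-yl]-2-methyloxiran-2-yl]methyl trifluoromethanesulfonate | O=S(=O)(OC[C@]1(C)O[C@@H]1CC/C(C)=C\CO[Si](C)(C)C(C)(C)C)C(F)(F)F | intermediate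
11 | 3-[(2S,3R)-3-[(3Z)-5-(TBSO)-3-methylpent-3-en-1-yl]-2-methyloxiran-2-yl]propanenitrile | N#CCC[C@]1(C)O[C@@H]1CC/C(C)=C\CO[Si](C)(C)C(C)(C)C | intermediate
12 | N-(diisobutylaluminio) imine of 13 | CC(C)C[Al](CC(C)C)N=CCC[C@]1(C)O[C@@H]1CC/C(C)=C\CO[Si](C)(C)C(C)(C)C | intermediate
13 | 3-[(2S,3R)-3-[(3Z)-5-(TBSO)-3-methylpent-3-en-1-yl]-2-methyloxiran-2-yl]propanal | O=CCC[C@]1(C)O[C@@H]1CC/C(C)=C\CO[Si](C)(C)C(C)(C)C | intermediate
14 | (4-hydroxybutyl)triphenylphosphonium bromide | OCCCC[P+](c1ccccc1)(c1ccccc1)c1ccccc1.[Br-] | starting material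
15 | 1-(TBSO)propan-2-one | CC(=O)CO[Si](C)(C)C(C)(C)C | starting material
16 | potassium 4-(triphenylphosphoranylidene)butan-1-olate | [K+].[O-]CCCC=P(c1ccccc1)(c1ccccc1)c1ccccc1 | intermediate
17 | (4Z)-6-(TBSO)-5-methylhex-4-en-1-ol | OCCC/C=C(/C)CO[Si](C)(C)C(C)(C)C | intermediate
18 | tert-butyl{[(2Z)-6-iodo-2-methylhex-2-en-1-yl]oxy}dimethylsilane | ICCC/C=C(/C)CO[Si](C)(C)C(C)(C)C | intermediate
19 | [(4Z)-6-(TBSO)-5-methylhex-4-en-1-yl]triphenylphosphonium iodide | CC(C)(C)[Si](C)(C)OC/C(C)=C\CCC[P+](c1ccccc1)(c1ccccc1)c1ccccc1.[I-] | intermediate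
20 | ylide of 19, [(4Z)-6-(TBSO)-5-methylhex-4-en-1-ylidene]triphenylphosphorane | CC(C)(C)[Si](C)(C)OC/C(C)=C\CCC=P(c1ccccc1)(c1ccccc1)c1ccccc1 | intermediate
21 | [(4Z)-6-(TBSO)-1-iodo-5-methylhex-4-en-1-yl]triphenylphosphonium iodide | CC(C)(C)[Si](C)(C)OC/C(C)=C\CCC(I)[P+](c1ccccc1)(c1ccccc1)c1ccccc1.[I-] | intermediate
22 | [(4Z)-6-(TBSO)-1-iodo-5-methylhex-4-en-1-ylidene]triphenylphosphorane | CC(C)(C)[Si](C)(C)OC/C(C)=C\CCC(I)=P(c1ccccc1)(c1ccccc1)c1ccccc1 | intermediate
23 | (2S,3R)-2-[(3Z,7Z)-9-(TBSO)-4-iodo-8-methylnona-3,7-dien-1-yl]-3-[(3Z)-5-(TBSO)-3-methylpent-3-en-1-yl]-2-methyloxirane | CC(C)(C)[Si](C)(C)OC/C(C)=C\CC/C(I)=C/CC[C@]1(C)O[C@@H]1CC/C(C)=C\CO[Si](C)(C)C(C)(C)C | intermediate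
24 | alkenyllithium from 23 (lithium in place of iodine, geometry retained) | CC(C)(C)[Si](C)(C)OC/C(C)=C\CC/C([Li])=C/CC[C@]1(C)O[C@@H]1CC/C(C)=C\CO[Si](C)(C)C(C)(C)C | intermediate
25 | lithium salt of acid 26 | CC(C)(C)[Si](C)(C)OC/C(C)=C\CC/C(C(=O)[O-])=C/CC[C@]1(C)O[C@@H]1CC/C(C)=C\CO[Si](C)(C)C(C)(C)C.[Li+] | intermediate
26 | (2Z)-2-[(3Z)-5-(TBSO)-4-methylpent-3-en-1-yl]-5-[(2S,3R)-3-[(3Z)-5-(TBSO)-3-methylpent-3-en-1-yl]-2-methyloxiran-2-yl]pent-2-enoic acid | CC(C)(C)[Si](C)(C)OC/C(C)=C\CC/C(C(=O)O)=C/CC[C@]1(C)O[C@@H]1CC/C(C)=C\CO[Si](C)(C)C(C)(C)C | intermediate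
27 | (7R)-3-[(3Z)-5-(TBSO)-4-methylpent-3-en-1-yl]-7-[(1R,4Z)-6-(TBSO)-1-hydroxy-4-methylhex-4-en-1-yl]-7-methyl-6,7-dihydrooxepin-2(5H)-one | CC(C)(C)[Si](C)(C)OC/C(C)=C\CCC1=CCC[C@](C)([C@H](O)CC/C(C)=C\CO[Si](C)(C)C(C)(C)C)OC1=O | intermediate
28 | (7R)-7-[(1R,4Z)-1,6-dihydroxy-4-methylhex-4-en-1-yl]-3-[(3Z)-5-hydroxy-4-methylpent-3-en-1-yl]-7-methyl-6,7-dihydrooxepin-2(5H)-one | C/C(=C/CCC1=CCC[C@](C)([C@H](O)CC/C(C)=C\CO)OC1=O)CO | target

**Step count and risks**

Total step count: 14. Longest linear sequence: 11 steps (steps 1–8, then 12, 13, 14).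

Steps most likely to fail:

1. Step 13 (key step). After protonation, the tertiary epoxide carbon may ionise faster than the seven-membered ring closes. That would lead to hydride shift, elimination, attack by the neighbouring trisubstituted alkene or partial loss of configuration at C7; the alkenyllithium may also be quenched by protonation before it meets CO2. Fallback: set out from 23. Brief mild acid hydration (catalytic HClO4, THF–H2O, 0 °C) should open the epoxide at the tertiary carbon with inversion to give the (2Z,6R,7R,10Z,14Z)-1,16-bis(TBSO)-11-iodo-3,7,15-trimethylhexadeca-2,10,14-triene-6,7-diol F1. Palladium-catalysed carbonylative lactonisation of the (Z)-iodoalkene (PdCl2(PPh3)2, CO 1 atm, Et3N, MeCN, 60 °C) then lets the tertiary hydroxyl trap the acyl–palladium species in the seven-membered mode (favoured over the eight-membered closure by the secondary hydroxyl), and the route is rejoined at 27.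

2. Step 12. The (Z)-selectivity of oxaphosphetane formation may erode, and iodine may be lost by proton and iodine transfer between the ylides, which would give iodine-free alkene. Fallback: set out from 13 and 15. Dibromo-olefination of 13 (CBr4, PPh3, Zn, CH2Cl2) gives the 1,1-dibromoalkene (2S,3R)-2-(4,4-dibromobut-3-en-1-yl)-3-[(3Z)-5-(TBSO)-3-methylpent-3-en-1-yl]-2-methyloxirane F2. Separately, (3-hydroxypropyl)triphenylphosphonium bromide (commercial) and 15 under the conditions of step 9 give (3Z)-5-(TBSO)-4-methylpent-3-en-1-ol F3, iodination as in step 10 gives tert-butyl{[(2Z)-5-iodo-2-methylpent-2-en-1-yl]oxy}dimethylsilane F4, and zinc insertion (Zn dust, LiCl, THF) gives the alkylzinc iodide F5. A trans-selective Negishi mono-alkylation of F2 with F5 (catalytic PdCl2[(2-Ph2PC6H4)2O], THF) replaces the bromine trans to the chain and gives the (Z)-bromoalkene (2S,3R)-2-[(3Z,7Z)-4-bromo-9-(TBSO)-8-methylnona-3,7-dien-1-yl]-3-[(3Z)-5-(TBSO)-3-methylpent-3-en-1-yl]-2-methyloxirane F6. Bromine–lithium exchange (t-BuLi, 2 equiv, Et2O, −78 °C) rejoins the route at alkenyllithium 24.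

3. Step 7. SN2 displacement at the carbon flanked by the quaternary epoxide carbon may be slow, so that decomposition of the triflate or attack of the carbanion on the epoxide competes. Fallback: set out from 9. Dess–Martin oxidation gives the epoxy aldehyde (2R,3R)-3-[(3Z)-5-(TBSO)-3-methylpent-3-en-1-yl]-2-methyloxirane-2-carbaldehyde F7 (same spatial arrangement; the descriptor changes by priority). Wittig olefination with methyl (triphenylphosphoranylidene)acetate gives methyl (2E)-3-[(2S,3R)-3-[(3Z)-5-(TBSO)-3-methylpent-3-en-1-yl]-2-methyloxiran-2-yl]prop-2-enoate F8. Diimide (from 2-nitrobenzenesulfonylhydrazide and Et3N) should reduce only the disubstituted conjugated alkene, without hydrogenolysis of the epoxide, to give methyl 3-[(2S,3R)-3-[(3Z)-5-(TBSO)-3-methylpent-3-en-1-yl]-2-methyloxiran-2-yl]propanoate F9. Reduction with i-Bu2AlH at −78 °C rejoins the route at 13.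

**Further compounds**

F1 | step 13 | (2Z,6R,7R,10Z,14Z)-1,16-bis(TBSO)-11-iodo-3,7,15-trimethylhexadeca-2,10,14-triene-6,7-diol | CC(C)(C)[Si](C)(C)OC/C(C)=C\CC/C(I)=C/CC[C@@](C)(O)[C@H](O)CC/C(C)=C\CO[Si](C)(C)C(C)(C)C
F2 | step 12 | (2S,3R)-2-(4,4-dibromobut-3-en-1-yl)-3-[(3Z)-5-(TBSO)-3-methylpent-3-en-1-yl]-2-methyloxirane | BrC(Br)=CCC[C@]1(C)O[C@@H]1CC/C(C)=C\CO[Si](C)(C)C(C)(C)C
F3 | step 12 | (3Z)-5-(TBSO)-4-methylpent-3-en-1-ol | OCC/C=C(/C)CO[Si](C)(C)C(C)(C)C
F4 | step 12 | tert-butyl{[(2Z)-5-iodo-2-methylpent-2-en-1-yl]oxy}dimethylsilane | ICC/C=C(/C)CO[Si](C)(C)C(C)(C)C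
F5 | step 12 | [(3Z)-5-(TBSO)-4-methylpent-3-en-1-yl]zinc iodide | I[Zn]CC/C=C(/C)CO[Si](C)(C)C(C)(C)C
F6 | step 12 | (2S,3R)-2-[(3Z,7Z)-4-bromo-9-(TBSO)-8-methylnona-3,7-dien-1-yl]-3-[(3Z)-5-(TBSO)-3-methylpent-3-en-1-yl]-2-methyloxirane | CC(C)(C)[Si](C)(C)OC/C(C)=C\CC/C(Br)=C/CC[C@]1(C)O[C@@H]1CC/C(C)=C\CO[Si](C)(C)C(C)(C)C
F7 | step 7 | (2R,3R)-3-[(3Z)-5-(TBSO)-3-methylpent-3-en-1-yl]-2-methyloxirane-2-carbaldehyde | O=C[C@]1(C)O[C@@H]1CC/C(C)=C\CO[Si](C)(C)C(C)(C)C
F8 | step 7 | methyl (2E)-3-[(2S,3R)-3-[(3Z)-5-(TBSO)-3-methylpent-3-en-1-yl]-2-methyloxiran-2-yl]prop-2-enoate | COC(=O)/C=C/[C@]1(C)O[C@@H]1CC/C(C)=C\CO[Si](C)(C)C(C)(C)C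
F9 | step 7 | methyl 3-[(2S,3R)-3-[(3Z)-5-(TBSO)-3-methylpent-3-en-1-yl]-2-methyloxiran-2-yl]propanoate | COC(=O)CC[C@]1(C)O[C@@H]1CC/C(C)=C\CO[Si](C)(C)C(C)(C)C
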